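**Strategy.** The flavonol is cut at both bonds of the C4 carbonyl carbon, which sits alone between C4a of ring A and the oxygen-bearing C3 of ring C; this carbon is delivered as carbon monoxide. A palladium-catalysed carbonylative α-arylation joins a symmetric, MOM-protected iodophloroglucinol (ring A), CO and the enolate of an α-benzyloxy ketone that already holds ring B, O3 and O4', creating C4a–C4 and C3–C4 in one operation. The resulting 2-benzyloxy-1,3-diketone is closed to ring C by acid, which also frees O5 and O7; O7 is then sulfated and the benzyl ethers are removed.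

Key step: step 5

Assumption: the target is drawn as the free hydrogen sulfate, so the sulfate is carried as its sodium salt and protonated only in the last operation; the free acid is expected to be hydrolytically labile and should be kept cold and freeze-dried at once.

**Step 1**
Reactants: 1 phloroglucinol (benzene-1,3,5-triol)
Product: 2 1,3,5-tris(methoxymethoxy)benzene
Conditions: MOMCl (4 equiv), i-Pr2NEt (5 equiv), CH2Cl2, 0 °C → rt
Reagents that add atoms: chloromethyl methyl ether, COCCl
Why: Williamson-type O-alkylation with an α-chloro ether (MOM ether formation), in which the hard electrophile and a mild amine base favour attack at oxygen over carbon of phloroglucinol.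

**Step 2**
Reactants: 2 1,3,5-tris(methoxymethoxy)benzene
Product: 3 2-iodo-1,3,5-tris(methoxymethoxy)benzene
Conditions: NIS (1.05 equiv), MeCN, 0 °C → rt, dark
Reagents that add atoms: N-iodosuccinimide, O=C1CCC(=O)N1I
Why: Electrophilic aromatic iodination (SEAr) of a tris-alkoxybenzene whose three ring positions are equivalent, so only one mono-iodide can form, and the neutral acid-free conditions spare the MOM acetals.

**Step 3**
Reactants: 4 benzyloxyacetyl chloride
Product: 5 2-(benzyloxy)-N-methoxy-N-methylacetamide
Conditions: MeNHOMe·HCl (1.1 equiv), Et3N (2.3 equiv), CH2Cl2, 0 °C → rt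
Reagents that add atoms: N,O-dimethylhydroxylamine hydrochloride, CNOC.Cl
Why: N-acylation of N,O-dimethylhydroxylamine by an acid chloride (Weinreb amide formation) is fast and leaves the benzyl ether untouched.

**Step 4**
Reactants: 6 1-(benzyloxy)-4-bromobenzene; 5 2-(benzyloxy)-N-methoxy-N-methylacetamide
Product: 8 2-(benzyloxy)-1-[4-(benzyloxy)phenyl]ethanone, via 4-(benzyloxy)phenylmagnesium bromide 7 (not isolated)
Conditions: Mg turnings (I2 crystal), THF, reflux; then 5, THF, 0 °C → rt; 1 M HCl
Reagents that add atoms: magnesium, [Mg] (retained in 7 only, not in 8)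
Why: Grignard formation followed by Weinreb ketone synthesis, in which the aryl Grignard adds once and the magnesium chelate holds the tetrahedral adduct until acidic work-up, so no tertiary alcohol should form.

**Step 5**
Reactants: 3 2-iodo-1,3,5-tris(methoxymethoxy)benzene; 8 2-(benzyloxy)-1-[4-(benzyloxy)phenyl]ethanone
Product: 10 2-(benzyloxy)-1-[4-(benzyloxy)phenyl]-3-[2,4,6-tris(methoxymethoxy)phenyl]propane-1,3-dione (racemic at C2; enolisable), via sodium (Z)-enolate of the benzyloxy ketone 9 (not isolated)
Conditions: 8 (2.2 equiv), NaN(SiMe3)2 (2.0 equiv), THF, 0 °C; then 3 (1.0 equiv), Pd(dba)2 (5 mol%), Xantphos (5 mol%), CO (1 atm), THF–1,4-dioxane, 70 °C; AcOH quench (surplus 8 recovered)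
Reagents that add atoms: carbon monoxide, [C-]#[O+]; sodium bis(trimethylsilyl)amide, [Na+].C[Si](C)(C)[N-][Si](C)(C)C (sodium retained in 9 only)
Why: Zerovalent palladium adds oxidatively to the C–I bond of 3, CO inserts to give an aroylpalladium iodide (divalent palladium), enolate 9 displaces iodide, and C–C reductive elimination from the carbon-bound palladium enolate releases the diketone as its sodium enolate and returns the catalyst, so C4a–C4 and C3–C4 are made in one cycle. The closest known reaction type is the palladium-catalysed carbonylative α-arylation of ketones with aryl iodides to 1,3-diketones. No ring is closed in this step. The carbon bearing the benzyloxy group becomes a stereocentre that is racemic and enolisable; no control is needed because it turns into the sp2 carbon C3 in step 6. The step needs carbonylative coupling to beat direct α-arylation and C-acylation to beat O-acylation: the two ortho MOM-oxy groups shield the arylpalladium species so that CO insertion comes before enolate transfer, and the wide bite angle of Xantphos favours acyl–carbon reductive elimination. Ketone 8 has a single enolisable carbon, the iodide is symmetric so neither partner poses a regiochemical question, and the second equivalent of 9 deprotonates the acidic product and so protects it from further acylation or cleavage.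

**Step 6**
Reactants: 10 2-(benzyloxy)-1-[4-(benzyloxy)phenyl]-3-[2,4,6-tris(methoxymethoxy)phenyl]propane-1,3-dione
Product: 12 3,4'-di-O-benzylkaempferol [3-(benzyloxy)-2-[4-(benzyloxy)phenyl]-5,7-dihydroxy-4H-chromen-4-one], via triphenol diketone 11 (not isolated)
Conditions: 3 M HCl in MeOH, THF co-solvent, 55 °C
Reagents that add atoms: none
Why: Acid-catalysed methanolysis of the three MOM acetals frees the phenols, and an ortho hydroxyl (either one, by symmetry) adds to the ring B ketone and loses water to give the aromatic pyranone of ring C, the cyclodehydration of an o-hydroxyaryl 1,3-diketone known from the Baker–Venkataraman flavone synthesis, under conditions that benzyl ethers tolerate.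

**Step 7**
Reactants: 12 3,4'-di-O-benzylkaempferol
Product: 14 sodium 3,4'-di-O-benzylkaempferol 7-O-sulfate, via pyridinium 3,4'-di-O-benzylkaempferol 7-O-sulfate 13 (not isolated)
Conditions: SO3·pyridine (2 equiv), pyridine, rt; then NaHCO3, H2O–MeOH; C18 chromatography
Reagents that add atoms: sulfur trioxide–pyridine complex, O=S(=O)([O-])[n+]1ccccc1; sodium hydrogen carbonate, [Na+].OC(=O)[O-]
Why: Phenol O-sulfation by a sulfur trioxide–amine complex should occur at O7 alone, because it is the most acidic and only unencumbered hydroxyl, O5 being held in a hydrogen bond to the C4 carbonyl and O3 and O4' being benzylated.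

**Step 8**
Reactants: 14 sodium 3,4'-di-O-benzylkaempferol 7-O-sulfate
Product: 16 kaempferol 7-O-sulfate [3,5-dihydroxy-2-(4-hydroxyphenyl)-4-oxo-4H-chromen-7-yl hydrogen sulfate], via sodium kaempferol 7-O-sulfate 15 (not isolated)
Conditions: H2 (1 atm), 10% Pd/C, MeOH–THF–H2O, rt; filter; then HCl (1.0 equiv, 0.1 M aq), 0 °C; C18 desalting, freeze-dry
Reagents that add atoms: none
Why: Catalytic hydrogenolysis of the two benzyl ethers over Pd/C leaves aryl sulfate salts and the flavonol core intact, and one equivalent of cold mineral acid then protonates the sulfate monoanion to the hydrogen sulfate.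

**Compound list**
1 | phloroglucinol | Oc1cc(O)cc(O)c1 | starting material
2 | 1,3,5-tris(methoxymethoxy)benzene | COCOc1cc(OCOC)cc(OCOC)c1 | intermediate
3 | 2-iodo-1,3,5-tris(methoxymethoxy)benzene | COCOc1cc(OCOC)c(I)c(OCOC)c1 | intermediate
4 | benzyloxyacetyl chloride | O=C(Cl)COCc1ccccc1 | starting material
5 | 2-(benzyloxy)-N-methoxy-N-methylacetamide | CON(C)C(=O)COCc1ccccc1 | intermediate
6 | 1-(benzyloxy)-4-bromobenzene | Brc1ccc(OCc2ccccc2)cc1 | starting material
7 | 4-(benzyloxy)phenylmagnesium bromide | Br[Mg]c1ccc(OCc2ccccc2)cc1 | intermediate (not isolated)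
8 | 2-(benzyloxy)-1-[4-(benzyloxy)phenyl]ethanone | O=C(COCc1ccccc1)c1ccc(OCc2ccccc2)cc1 | intermediate
9 | sodium (Z)-2-(benzyloxy)-1-[4-(benzyloxy)phenyl]ethen-1-olate (chelated geometry presumed) | [Na+].[O-]/C(=C\OCc1ccccc1)c1ccc(OCc2ccccc2)cc1 | intermediate (not isolated)
10 | 2-(benzyloxy)-1-[4-(benzyloxy)phenyl]-3-[2,4,6-tris(methoxymethoxy)phenyl]propane-1,3-dione (racemic) | O=C(c1ccc(OCc2ccccc2)cc1)C(OCc1ccccc1)C(=O)c1c(OCOC)cc(OCOC)cc1OCOC | intermediate
11 | 2-(benzyloxy)-1-[4-(benzyloxy)phenyl]-3-(2,4,6-trihydroxyphenyl)propane-1,3-dione (racemic) | O=C(c1ccc(OCc2ccccc2)cc1)C(OCc1ccccc1)C(=O)c1c(O)cc(O)cc1O | intermediate (not isolated)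
12 | 3,4'-di-O-benzylkaempferol | O=c1c(OCc2ccccc2)c(-c2ccc(OCc3ccccc3)cc2)oc2cc(O)cc(O)c12 | intermediate
13 | pyridinium 3,4'-di-O-benzylkaempferol 7-O-sulfate | O=c1c(OCc2ccccc2)c(-c2ccc(OCc3ccccc3)cc2)oc2cc(OS(=O)(=O)[O-])cc(O)c12.c1cc[nH+]cc1 | intermediate (not isolated)
14 | sodium 3,4'-di-O-benzylkaempferol 7-O-sulfate | O=c1c(OCc2ccccc2)c(-c2ccc(OCc3ccccc3)cc2)oc2cc(OS(=O)(=O)[O-])cc(O)c12.[Na+] | intermediate
15 | sodium kaempferol 7-O-sulfate | O=c1c(O)c(-c2ccc(O)cc2)oc2cc(OS(=O)(=O)[O-])cc(O)c12.[Na+] | intermediate (not isolated)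
16 | kaempferol 7-O-sulfate | O=c1c(O)c(-c2ccc(O)cc2)oc2cc(OS(=O)(=O)O)cc(O)c12 | target

**Step count.** Total: 8 steps. Longest linear sequence: 6 steps (steps 1, 2, 5, 6, 7, 8 from phloroglucinol; the ketone branch through steps 3, 4, 5, 6, 7, 8 is equally long).

**Steps most likely to fail**

1. Step 5 (carbonylative coupling). The aroylpalladium intermediate may be captured at the enolate oxygen or by the silylamide, or CO insertion may be outrun by reduction or direct arylation of the hindered iodide. The fallback uses classical acylation chemistry without palladium or CO and sets out from 2. Ortho-lithiation (n-BuLi, THF, 0 °C) between two MOM-oxy groups should give [2,4,6-tris(methoxymethoxy)phenyl]lithium F1. Acylation of F1 by Weinreb amide 5 (NH4Cl work-up) should give 2-(benzyloxy)-1-[2,4,6-tris(methoxymethoxy)phenyl]ethanone F2. A crossed Claisen condensation of the enolate of F2 (NaH, THF, reflux) with commercial methyl 4-(benzyloxy)benzoate (COC(=O)c1ccc(OCc2ccccc2)cc1) then makes the C2–C3 bond instead and comes back to the route at diketone 10.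

2. Step 7 (sulfation). Transfer of sulfur trioxide may stall or spread to the chelated 5-hydroxyl, and the ionic product may lose sulfate or be lost during chromatography. The fallback carries the sulfate as a neutral protected diester and sets out from 12. 2,2,2-Trichloroethyl chlorosulfate (ClS(=O)(=O)OCC(Cl)(Cl)Cl), Et3N and catalytic DMAP in THF at 0 °C should give 3,4'-di-O-benzylkaempferol 7-O-(2,2,2-trichloroethyl sulfate) F3, which can be purified on silica and checked for regiochemistry. Reductive removal of the trichloroethyl group (Zn dust, HCO2NH4, MeOH, rt) leaves the benzyl ethers and gives ammonium 3,4'-di-O-benzylkaempferol 7-O-sulfate F4. Treatment with NaHCO3 and evaporation exchanges the cation and comes back to the route at 14.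

3. Step 8 (debenzylation in the presence of the sulfate). Hydrogenolysis may stall on the sparingly soluble salt, because traces of pyridine or sulfur species can inhibit the palladium surface, and prolonged treatment may strip the sulfate. The fallback removes the benzyl groups before any sulfate exists and uses base-labile acetates instead; it sets out from 12.
   - Hydrogenolysis of 12 (H2, 10% Pd/C, EtOAc–MeOH) gives kaempferol F5.
   - Ac2O–pyridine with catalytic DMAP gives 3,5,7,4'-tetra-O-acetylkaempferol F6.
   - Selective thiolysis of the most activated 7-O-acetyl group (PhSH, imidazole, N-methylpyrrolidone, 0 °C → rt) gives 3,5,4'-tri-O-acetylkaempferol F7.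
   - SO3·pyridine in pyridine gives pyridinium 3,5,4'-tri-O-acetylkaempferol 7-O-sulfate F8.
   - Methoxide transesterification (NaOMe, MeOH, 0 °C, argon, then neutralisation with AcOH) removes the acetates and exchanges the cation.
   
   This comes back to the route at 15, which is protonated to 16 as in step 8.

**Further compounds**
F1 | step 5 | [2,4,6-tris(methoxymethoxy)phenyl]lithium | [Li]c1c(OCOC)cc(OCOC)cc1OCOC
F2 | step 5 | 2-(benzyloxy)-1-[2,4,6-tris(methoxymethoxy)phenyl]ethanone | O=C(COCc1ccccc1)c1c(OCOC)cc(OCOC)cc1OCOC
F3 | step 7 | 3,4'-di-O-benzylkaempferol 7-O-(2,2,2-trichloroethyl sulfate) | O=c1c(OCc2ccccc2)c(-c2ccc(OCc3ccccc3)cc2)oc2cc(OS(=O)(=O)OCC(Cl)(Cl)Cl)cc(O)c12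
F4 | step 7 | ammonium 3,4'-di-O-benzylkaempferol 7-O-sulfate | O=c1c(OCc2ccccc2)c(-c2ccc(OCc3ccccc3)cc2)oc2cc(OS(=O)(=O)[O-])cc(O)c12.[NH4+]
F5 | step 8 | kaempferol | O=c1c(O)c(-c2ccc(O)cc2)oc2cc(O)cc(O)c12
F6 | step 8 | 3,5,7,4'-tetra-O-acetylkaempferol | CC(=O)Oc1ccc(-c2oc3cc(OC(C)=O)cc(OC(C)=O)c3c(=O)c2OC(C)=O)cc1
F7 | step 8 | 3,5,4'-tri-O-acetylkaempferol | CC(=O)Oc1ccc(-c2oc3cc(O)cc(OC(C)=O)c3c(=O)c2OC(C)=O)cc1
F8 | step 8 | pyridinium 3,5,4'-tri-O-acetylkaempferol 7-O-sulfate | CC(=O)Oc1ccc(-c2oc3cc(OS(=O)(=O)[O-])cc(OC(C)=O)c3c(=O)c2OC(C)=O)cc1.c1cc[nH+]cc1
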